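**Assumption (one line):** (6Z) is read from the given SMILES: the CH2OH on C(a) is cis to the allylic CH2 that carries the butenolide, and the C(Me)=CH alkene is E.

## Retrosynthetic overview
1. The butenolide (last ring formed) comes from a Bestmann-ylide annulation (intramolecular Wittig) of the (R)-α-hydroxy ketone **22**.
2. The C5 stereocentre comes from (R)-PMB-glycidyl ether **14**, made by ketoreductase reduction of the prochiral chloroketone **12**. Epoxide opening by the Z-alkenyl-Mg from iodide **9** forms the C(b)–C(c) bond. The ketone is then built from the primary alcohol by oxidation, LiCH2OMOM addition and re-oxidation.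
3. The Z-iodide **9** comes from Cu-catalysed anti-carbomagnesiation of propargyl alcohol with a homoallyl Grignard. That Grignard carries an E-trisubstituted alkene made by Julia ring-opening of a cyclopropyl carbinol from dihydro-β-ionone.
4. Ring order: the cyclohexene arrives intact from β-ionone, the butenolide is formed last, and a final double MOM removal gives the target.

## Route

**Step 1**
Reactants: **1** β-ionone, (3E)-4-(2,6,6-trimethylcyclohex-1-en-1-yl)but-3-en-2-one
Product: **2** dihydro-β-ionone, 4-(2,6,6-trimethylcyclohex-1-en-1-yl)butan-2-one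
Conditions: H2 (1 atm), RhCl(PPh3)3 (2 mol%), toluene, 25 °C
Reagents that add atoms: H2, [H][H]
Why: Wilkinson hydrogenation reduces only the disubstituted enone C=C. The tetrasubstituted ring alkene and the ketone are untouched. No stereocentre is formed.

**Step 2**
Reactants: **2**; **3** cyclopropylmagnesium bromide
Product: **4** 2-cyclopropyl-4-(2,6,6-trimethylcyclohex-1-en-1-yl)butan-2-ol
Conditions: **3** (1.5 equiv), CeCl3 (1.5 equiv), THF, 0→25 °C; aq NH4Cl
Reagents that add atoms: none
Why: Grignard 1,2-addition to the methyl ketone. CeCl3 suppresses enolisation. The product is a racemic tertiary alcohol whose stereocentre is destroyed in the next step.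

**Step 3**
Reactant: **4**
Product: **5** 1-[(3E)-6-bromo-3-methylhex-3-en-1-yl]-2,6,6-trimethylcyclohex-1-ene
Conditions: 48% aq HBr, ZnBr2 (cat.), CH2Cl2, 0 °C, 45 min; then AgNO3–SiO2 chromatography
Reagents that add atoms: hydrobromic acid, Br
Why: Julia cyclopropylcarbinyl→homoallyl rearrangement. A chair-like cation opening with bromide capture gives the E-trisubstituted alkene (about 9:1), and chromatography removes the Z isomer.

**Step 4**
Reactant: **5**
Product: **6** (3E)-4-methyl-6-(2,6,6-trimethylcyclohex-1-en-1-yl)hex-3-en-1-ylmagnesium bromide (THF solution, titrated)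
Conditions: Mg turnings (1.5 equiv), I2 (cat.), THF, 40 °C, 2 h
Reagents that add atoms: magnesium, [Mg]
Why: Oxidative insertion into a primary alkyl bromide. Homoallyl Grignards are configurationally stable and the alkene is untouched.

**Step 5**
Reactants: **6** (3 equiv); **7** propargyl alcohol
Product: **8** (2Z)-3-iodo-2-[(3E)-4-methyl-6-(2,6,6-trimethylcyclohex-1-en-1-yl)hex-3-en-1-yl]prop-2-en-1-ol
Conditions: CuI (10 mol%), THF, 0→25 °C, 3 h; then I2 (3.5 equiv), −78→0 °C; aq Na2S2O3
Reagents that add atoms: iodine, II
Why: Cu-catalysed carbomagnesiation of the propargylic alkoxide. The R group adds at C2 and Mg at C3, held cis to CH2O in a five-membered oxa-magnesacycle (anti addition). I2 cleaves C–Mg with retention, giving the Z-iodide, so the future CH2(c) will be cis to CH2OH.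

**Step 6**
Reactant: **8**
Product: **9** MOM ether of **8**: (Z)-I–CH=C(CH2OCH2OCH3)–CH2CH2–CH=C(Me)(E)–CH2CH2-(2,6,6-trimethylcyclohexenyl)
Conditions: MOMCl (2 equiv), i-Pr2NEt (3 equiv), CH2Cl2, 0→25 °C
Reagents that add atoms: chloromethyl methyl ether, ClCOC
Why: Williamson-type protection of the primary alcohol. The MOM ether survives organometallic exchange and is removed at the end.

**Step 7**
Reactants: **10** 1,3-dichloroacetone; **11** 4-methoxybenzyl alcohol
Product: **12** 1-chloro-3-[(4-methoxybenzyl)oxy]propan-2-one
Conditions: **11** + NaH (1.0 equiv), THF, 0 °C; this alkoxide is added dropwise to **10** (3 equiv), THF, −20→0 °C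
Reagents that add atoms: none
Why: SN2 at an α-halo ketone. Excess **10** suppresses the bis-ether. The product is a prochiral ketone with two different CH2X arms.

**Step 8**
Reactant: **12**
Product: **13** (2S)-1-chloro-3-[(4-methoxybenzyl)oxy]propan-2-ol
Conditions: (S)-selective ketoreductase from a KRED panel, NADP+ (0.1 mol%), D-glucose, glucose dehydrogenase, 100 mM KPi pH 7.0, 10% iPrOH or DMSO, 30 °C
Reagents that add atoms: none
Why: Enzyme-catalysed asymmetric ketone reduction (NADPH-dependent oxidoreductase). The active site distinguishes CH2Cl from CH2OPMB and delivers hydride to one enantiotopic face. This sets the only stereocentre of the target (≥98% ee expected).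

**Step 9**
Reactant: **13**
Product: **14** (2R)-2-{[(4-methoxybenzyl)oxy]methyl}oxirane
Conditions: K2CO3 (2 equiv), MeOH, 0→25 °C, 3 h
Reagents that add atoms: none
Why: Intramolecular SN2 of the alkoxide on the primary C–Cl. The stereocentre is not involved, and the descriptor changes from S to R only because the CIP priorities change.

**Step 10**
Reactants: **9**; **14** (1.5 equiv)
Product: **15** (2R,4Z)-2-hydroxy-1-PMBO-alkene: MOMOCH2–C(R)=CH–CH2–CH(OH)–CH2OPMB with R = the (3E)-4-methyl-6-(trimethylcyclohexenyl)hex-3-enyl chain; CH2OMOM cis to the CH2 that is bonded to C(OH)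
Conditions: i-PrMgCl·LiCl (1.2 equiv), THF, −20 °C, 1 h; then CuI (10 mol%) and **14**, −20→0 °C
Reagents that add atoms: none
Why: I/Mg exchange retains the alkene geometry. Cu-catalysed SN2 opening at the unhindered terminal epoxide carbon forms the C(b)–C(c) bond and leaves the stereocentre untouched.

**Step 11**
Reactant: **15**
Product: **16** triethylsilyl ether of **15**
Conditions: TESCl (1.5 equiv), imidazole (3 equiv), DMF, 0→25 °C, 2 h
Reagents that add atoms: chlorotriethylsilane, CC[Si](CC)(CC)Cl
Why: Silylation of the secondary alcohol protects it through the following oxidations and organometallic addition.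

**Step 12**
Reactant: **16**
Product: **17** primary alcohol: …CH2–CH(OTES)–CH2OH, (2R)
Conditions: DDQ (1.2 equiv), CH2Cl2/pH 7 phosphate buffer (18:1), 0 °C, 30 min
Reagents that add atoms: none
Why: Oxidative PMB removal. The buffer protects the TES and MOM groups, and the isolated alkenes are inert at 0 °C.

**Step 13**
Reactant: **17**
Product: **18** (2R)-2-(triethylsilyloxy) aldehyde: …CH2–CH(OTES)–CHO
Conditions: Dess–Martin periodinane (1.5 equiv), NaHCO3, CH2Cl2, 0→25 °C, 1 h (product used crude)
Reagents that add atoms: none
Why: Mild, non-basic oxidation of the primary alcohol, so the α-silyloxy aldehyde does not epimerise.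

**Step 14**
Reactants: **18**; **19** tributyl(methoxymethoxymethyl)stannane
Product: **20** …CH2–CH(OTES)–CH(OH)–CH2OMOM (mixture of diastereomers at the new carbinol; the C5 centre is unchanged)
Conditions: **19** (2.5 equiv) + n-BuLi (2.4 equiv), THF, −78 °C, 15 min; then **18**, −78 °C, 30 min
Reagents that add atoms: none
Why: Sn/Li exchange (Still) gives LiCH2OMOM, which adds 1,2 to the aldehyde at −78 °C. The new carbinol stereocentre is removed in the next step.

**Step 15**
Reactant: **20**
Product: **21** …CH2–CH(OTES)–C(=O)–CH2OMOM
Conditions: Dess–Martin periodinane (2 equiv), NaHCO3, CH2Cl2, 25 °C, 1 h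
Reagents that add atoms: none
Why: Buffered oxidation of the secondary alcohol to the ketone without enolisation.

**Step 16**
Reactant: **21**
Product: **22** (R)-α-hydroxy ketone: …CH2–CH(OH)–C(=O)–CH2OMOM
Conditions: PPTS (0.3 equiv), MeOH/CH2Cl2 (2:1), 25 °C, 4 h
Reagents that add atoms: none
Why: Mild acid methanolysis removes only the TES ether. MOM ethers are stable to PPTS/MeOH at room temperature, and no base is present, so the α-centre is not epimerised.

**Step 17**
Reactants: **22**; **23** (triphenylphosphoranylidene)ketene, Ph3P=C=C=O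
Product: **24** (5R)-5-[alkenyl]-4-(methoxymethoxymethyl)furan-2(5H)-one; both MOM ethers retained
Conditions: **23** (1.5 equiv), toluene, 25 °C, 1 h, then 80 °C, 6 h
Reagents that add atoms: none
Why: Bestmann annulation. The OH adds to the ketene to give an ester ylide, which undergoes intramolecular Wittig with the ketone to close the butenolide. The conditions are neutral, so the γ-stereocentre is retained.

**Step 18**
Reactant: **24**
Product: **25** (6Z)-neomanoalide
Conditions: ZnBr2 (6 equiv), n-PrSH (12 equiv), CH2Cl2, 0 °C, 1 h
Reagents that add atoms: none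
Why: Lewis acid/thiol cleavage of both primary MOM ethers under non-basic, non-protic-acid conditions. The lactone and the γ-stereocentre, the alkenes and the Z/E geometries are preserved. The product is the target.

## Compound list
| # | Name | SMILES | Role |
|---|---|---|---|
| 1 | β-ionone | CC(=O)/C=C/C1=C(C)CCCC1(C)C | starting material |
| 2 | dihydro-β-ionone | CC(=O)CCC1=C(C)CCCC1(C)C | intermediate |
| 3 | cyclopropylmagnesium bromide | Br[Mg]C1CC1 | starting material |
| 4 | cyclopropyl tertiary carbinol | CC(O)(C1CC1)CCC1=C(C)CCCC1(C)C | intermediate |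
| 5 | (E)-homoallylic bromide | BrCC/C=C(C)/CCC1=C(C)CCCC1(C)C | intermediate |
| 6 | homoallylic Grignard | Br[Mg]CC/C=C(C)/CCC1=C(C)CCCC1(C)C | intermediate |
| 7 | propargyl alcohol | C#CCO | starting material |
| 8 | (Z)-iodo allylic alcohol | OC/C(CC/C=C(C)/CCC1=C(C)CCCC1(C)C)=C\I | intermediate |
| 9 | MOM ether of 8 | COCOC/C(CC/C=C(C)/CCC1=C(C)CCCC1(C)C)=C\I | intermediate |
| 10 | 1,3-dichloroacetone | O=C(CCl)CCl | starting material |
| 11 | 4-methoxybenzyl alcohol | COc1ccc(CO)cc1 | starting material |
| 12 | 1-chloro-3-(PMBO)propan-2-one | COc1ccc(COCC(=O)CCl)cc1 | intermediate |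
| 13 | (2S)-1-chloro-3-(PMBO)propan-2-ol | COc1ccc(COC[C@H](O)CCl)cc1 | intermediate |
| 14 | (2R)-PMB glycidyl ether | COc1ccc(COC[C@H]2CO2)cc1 | intermediate |
| 15 | coupled (R)-secondary alcohol | COCOC/C(CC/C=C(C)/CCC1=C(C)CCCC1(C)C)=C\C[C@@H](O)COCc1ccc(OC)cc1 | intermediate |
| 16 | TES ether | COCOC/C(CC/C=C(C)/CCC1=C(C)CCCC1(C)C)=C\C[C@@H](O[Si](CC)(CC)CC)COCc1ccc(OC)cc1 | intermediate |
| 17 | primary alcohol | COCOC/C(CC/C=C(C)/CCC1=C(C)CCCC1(C)C)=C\C[C@@H](O[Si](CC)(CC)CC)CO | intermediate |
| 18 | α-silyloxy aldehyde | COCOC/C(CC/C=C(C)/CCC1=C(C)CCCC1(C)C)=C\C[C@@H](O[Si](CC)(CC)CC)C=O | intermediate |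
| 19 | Bu3SnCH2OMOM | CCCC[Sn](CCCC)(CCCC)COCOC | starting material |
| 20 | secondary carbinol (diastereomer mixture at new carbinol) | COCOC/C(CC/C=C(C)/CCC1=C(C)CCCC1(C)C)=C\C[C@@H](O[Si](CC)(CC)CC)C(O)COCOC | intermediate |
| 21 | α-silyloxy ketone | COCOC/C(CC/C=C(C)/CCC1=C(C)CCCC1(C)C)=C\C[C@@H](O[Si](CC)(CC)CC)C(=O)COCOC | intermediate |
| 22 | (R)-α-hydroxy ketone | COCOC/C(CC/C=C(C)/CCC1=C(C)CCCC1(C)C)=C\C[C@@H](O)C(=O)COCOC | intermediate |
| 23 | Ph3P=C=C=O | O=C=C=P(c1ccccc1)(c1ccccc1)c1ccccc1 | starting material |
| 24 | bis-MOM butenolide | COCOC/C(CC/C=C(C)/CCC1=C(C)CCCC1(C)C)=C\C[C@H]2OC(=O)C=C2COCOC | intermediate |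
| 25 | (6Z)-neomanoalide | CC1=C(CC/C(C)=C/CC/C(=C/C[C@H]2OC(=O)C=C2CO)CO)C(C)(C)CCC1 | target |

## Totals
- Total steps: 18.
- Longest linear sequence: 15 steps (β-ionone → 25).

## Three steps most likely to fail
1. **Step 5 (carbomagnesiation/iodination).** Regio- or stereoselectivity may fall off with the long homoallyl Grignard, or the iodide may be contaminated with the E isomer.
   - Fallback (different approach): lock the Z-alkene in a ring.
   - Couple 4-tosyloxy-2(5H)-furanone (from tetronic acid) with **6** (Fe/Ni Kumada) to give the 4-alkylbutenolide, then reduce with LiAlH4 to the Z-diol.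
   - Convert the CH2OH on the alkene carbon to the allylic bromide, then couple with vinylMgBr (Li2CuCl4). Hydroborate the terminal alkene with 9-BBN, oxidise to the aldehyde, and set C5 by L-proline-catalysed α-aminoxylation.
   - Rejoin the route at the aldehyde (Step 14).
2. **Step 17 (Bestmann annulation).** The α-hydroxy ketone may epimerise or convert poorly at 80 °C.
   - Fallback (different approach): Still–Gennari olefination of ketone **21** with (CF3CH2O)2P(O)CH2CO2Me to give the Z-enoate.
   - Then remove the TES group with PPTS/MeOH, so that the Z-γ-hydroxy enoate lactonises; the E isomer cannot lactonise and is separated.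
   - This replaces the intramolecular Wittig with olefination followed by lactonisation.
3. **Step 18 (double MOM removal).** The Lewis acid/thiol conditions may damage the alkenes or the lactone.
   - Fallback (different approach): switch the C(a) oxygen protection to TBS at Step 6.
   - Install the C4 side as an acetoxymethyl ketone (acid → acid chloride → TMSCHN2 → AcOH) instead of adding LiCH2OMOM.
   - After the Bestmann step, remove the TBS with HF·pyridine and the acetate with a lipase (hydrolase, CAL-B) under neutral conditions.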